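- Retrosynthesis: the seventeen alkyl ethers are cleaved last. The ether bonds B–O–A, C–O–B, D–O–C, E–O–D and F–O–E are then cut in that order, each into a chain phenol and a formyl-activated aryl halide whose CHO stands for the next phenol oxygen.
- The sixth ether, F–O–G, is not cut. Ring G is a 1-aryloxy-3,4,5-trioxygenated benzene whose ether carbon C1 lies between two C–H carbons (C2, C6). C1–C2 can therefore come from an aryloxyacetylene and C3–C6 with their three oxygens from a 3,4-dialkoxycyclobutenone; ring G is cut at C2–C3 and C1–C6.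
- The oxygen between rings F and G, crowded by two ortho oxygens on ring F, is thus placed on ring F as an ynol ether before ring G exists.
- Forward: ring F (from 2,6-dimethoxybenzoquinone) becomes the ynol ether and benzannulation builds ring G. Rings E, D, C, B and A follow one at a time (Ullmann coupling for rings E and C, SNAr for rings D, B and A, each followed by Dakin-type oxidation), and BBr3 frees all eighteen hydroxyls.
- Stereochemistry: the target is achiral and has no stereocentre; the one racemic centre on the way (C4 of the cyclobutenone) becomes an aromatic carbon.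

Key step: step 6

Remark: rings are lettered A to G from the 2,4,6-trihydroxyphenoxy end, and the two halo aldehydes used for chain extension (2-bromo-3,4,5-trimethoxybenzaldehyde and 4-fluoro-3,5-dimethoxybenzaldehyde) are taken as purchasable.

Step 1
Reactants: 1 quinone 2,6-dimethoxy-1,4-benzoquinone
Product: 2 hydroquinone 2,6-dimethoxybenzene-1,4-diol
Conditions: Na2S2O4, THF/H2O, rt, argon
Reagents that add atoms: none
Why: Reduction of a benzoquinone to its hydroquinone by Na2S2O4 is fast and clean in a two-phase medium (quinone reduction), and the air-sensitive diol is taken on directly.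

Step 2
Reactants: 2 hydroquinone 2,6-dimethoxybenzene-1,4-diol
Product: 3 mono-silyl ether 2,6-dimethoxy-4-(triisopropylsilyloxy)phenol
Conditions: TIPSCl (1.05 equiv), imidazole, DMF, 0 °C
Reagents that add atoms: triisopropylsilyl chloride (TIPSCl), CC(C)[Si](Cl)(C(C)C)C(C)C
Why: The bulky silyl chloride should react only at the hydroxyl flanked by two C–H positions, the other being shielded by two ortho methoxy groups (sterically controlled silyl ether formation), and the triisopropylsilyl group is chosen because it tolerates the phenoxide and n-BuLi of the next two steps.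

Step 3
Reactants: 3 mono-silyl ether 2,6-dimethoxy-4-(triisopropylsilyloxy)phenol; 4 trichloroethylene
Product: 7 dichlorovinyl ether (E)-1,2-dichlorovinyl 2,6-dimethoxy-4-(triisopropylsilyloxy)phenyl ether, via potassium phenoxide 5 (not isolated), via dichloroacetylene 6 (not isolated)
Conditions: KH, THF, 0 °C; then Cl2C=CHCl, THF/DMF, rt to 50 °C
Reagents that add atoms: none
Why: The phenoxide dehydrochlorinates trichloroethylene and adds to the dichloroacetylene so formed, followed by anti protonation (base-mediated synthesis of 1,2-dichlorovinyl ethers from phenols), a small linear electrophile being well suited to an oxygen flanked by two ortho substituents.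

Step 4
Reactants: 7 dichlorovinyl ether (E)-1,2-dichlorovinyl 2,6-dimethoxy-4-(triisopropylsilyloxy)phenyl ether
Product: 10 ring F ynol ether ethynyl 2,6-dimethoxy-4-(triisopropylsilyloxy)phenyl ether, via chloroethynyl ether 8 (not isolated), via lithium acetylide 9 (not isolated)
Conditions: n-BuLi (2.3 equiv), THF, −78 to −40 °C; then H2O, −78 °C to rt
Reagents that add atoms: none
Why: One equivalent of n-BuLi eliminates HCl to the chloroalkyne and a second effects chlorine–lithium exchange, so that neutral protonation of the acetylide releases the terminal aryl ynol ether (dichlorovinyl ether route to ynol ethers), which is used at once.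

Step 5
Reactants: 11 methoxyacetyl chloride; 12 ethoxyacetylene
Product: 14 cyclobutenone 3-ethoxy-4-methoxycyclobut-2-en-1-one (racemic), via methoxyketene 13 (not isolated)
Conditions: Et3N (slow addition), ethoxyacetylene (2 equiv), Et2O, 0 °C to rt
Reagents that add atoms: none
Why: Methoxyketene formed by dehydrochlorination is trapped by the electron-rich alkyne, whose unsubstituted carbon bonds to the ketene carbonyl carbon, placing ethoxy at C3 and methoxy at C4 (ketene–alkoxyacetylene (2+2) cycloaddition); the racemic C4 centre is erased in step 6.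

Step 6
Reactants: 10 ring F ynol ether ethynyl 2,6-dimethoxy-4-(triisopropylsilyloxy)phenyl ether; 14 cyclobutenone 3-ethoxy-4-methoxycyclobut-2-en-1-one
Product: 19 F–G phenol 5-[2,6-dimethoxy-4-(triisopropylsilyloxy)phenoxy]-3-ethoxy-2-methoxyphenol, via vinylketene 15 (not isolated), via vinylcyclobutenone 16 (not isolated), via dienylketene 17 (not isolated), via cyclohexadienone 18 (not isolated)
Conditions: toluene, 80 °C then 110 °C, argon, ring F ynol ether (1.3 equiv)
Reagents that add atoms: none
Why: Proposed new method: heating opens 14 by 4π-electrocyclic ring opening (methoxy rotating outward) to vinylketene 15, whose carbonyl carbon is attacked by the oxygen-free alkyne carbon of 10 in a (2+2) cycloaddition to give vinylcyclobutenone 16; a second 4π opening gives dienylketene 17, which closes to dienone 18 and tautomerises to phenol 19. The closest known reaction type is the Danheiser benzannulation of cyclobutenones with alkyl ynol ethers, siloxyalkynes and ynamides; what is untested is the pairing of an aryl ynol ether with a 3,4-dialkoxycyclobutenone, and the electronic demand (electron-rich alkyne, electrophilic ketene) is unchanged. Ring G closes by thermal disrotatory 6π-electrocyclisation of 17, which re-forms the bond between the former carbonyl carbon and the methoxylated carbon and is made irreversible by enolisation to the arene. No stereocentre is created, and the racemic centre of 14 becomes an aromatic carbon. The step needs one regiochemistry, aryloxy meta to the new hydroxyl and para to the methoxy group, and this is fixed by the polarisation of the ynol ether, whose unsubstituted carbon is the nucleophilic one. The aryl ynol ether has no alkyl C–H beta to oxygen for a retro-ene loss, so it should survive the temperature at which 14 opens, and the small excess of 10 keeps free vinylketene from acylating 19.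

Step 7
Reactants: 19 F–G phenol 5-[2,6-dimethoxy-4-(triisopropylsilyloxy)phenoxy]-3-ethoxy-2-methoxyphenol
Product: 20 F–G silyl ether [4-(3-ethoxy-4,5-dimethoxyphenoxy)-3,5-dimethoxyphenoxy]triisopropylsilane
Conditions: MeI, K2CO3, acetone, 50 °C
Reagents that add atoms: iodomethane (MeI), CI
Why: The only free phenol is alkylated by MeI under mild K2CO3 conditions that leave the triisopropylsilyl aryl ether intact (Williamson ether synthesis).

Step 8
Reactants: 20 F–G silyl ether [4-(3-ethoxy-4,5-dimethoxyphenoxy)-3,5-dimethoxyphenoxy]triisopropylsilane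
Product: 21 F–G dimer phenol 4-(3-ethoxy-4,5-dimethoxyphenoxy)-3,5-dimethoxyphenol
Conditions: Bu4NF, AcOH, THF, 0 °C
Reagents that add atoms: none
Why: Fluoride cleaves the Si–O bond selectively (fluoride desilylation), and the acetic acid buffer keeps the electron-rich phenoxide from building up.

Step 9
Reactants: 21 F–G dimer phenol 4-(3-ethoxy-4,5-dimethoxyphenoxy)-3,5-dimethoxyphenol; 22 bromo aldehyde 2-bromo-3,4,5-trimethoxybenzaldehyde
Product: 23 trimer aldehyde 2-[4-(3-ethoxy-4,5-dimethoxyphenoxy)-3,5-dimethoxyphenoxy]-3,4,5-trimethoxybenzaldehyde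
Conditions: CuI (10 mol %), N,N-dimethylglycine hydrochloride (30 mol %), Cs2CO3, 1,4-dioxane, 100 °C, argon
Reagents that add atoms: none
Why: An unhindered phenol couples under CuI catalysis to an aryl bromide whose ortho formyl group accelerates the substitution (Ullmann diaryl ether synthesis), the same arrangement as in the established ether couplings of 2-bromo-3,4,5-trialkoxybenzoyl compounds.

Step 10
Reactants: 23 trimer aldehyde 2-[4-(3-ethoxy-4,5-dimethoxyphenoxy)-3,5-dimethoxyphenoxy]-3,4,5-trimethoxybenzaldehyde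
Product: 25 trimer phenol 2-[4-(3-ethoxy-4,5-dimethoxyphenoxy)-3,5-dimethoxyphenoxy]-3,4,5-trimethoxyphenol, via trimer formate 24 (not isolated)
Conditions: mCPBA, CH2Cl2, 0 °C to rt; aqueous NaHCO3 wash; then K2CO3 (cat.), MeOH, rt, argon
Reagents that add atoms: 3-chloroperoxybenzoic acid (mCPBA), OOC(=O)c1cccc(Cl)c1
Why: The aryl group carrying a para methoxy and an ortho aryloxy donor migrates in preference to hydride (Baeyer–Villiger oxidation of an aryl aldehyde, Dakin-type), and methanolysis of the formate frees the ring E hydroxyl.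

Step 11
Reactants: 25 trimer phenol 2-[4-(3-ethoxy-4,5-dimethoxyphenoxy)-3,5-dimethoxyphenoxy]-3,4,5-trimethoxyphenol; 26 fluoro aldehyde 4-fluoro-3,5-dimethoxybenzaldehyde
Product: 27 tetramer aldehyde 4-{2-[4-(3-ethoxy-4,5-dimethoxyphenoxy)-3,5-dimethoxyphenoxy]-3,4,5-trimethoxyphenoxy}-3,5-dimethoxybenzaldehyde
Conditions: Cs2CO3, DMSO, 120 °C, argon
Reagents that add atoms: none
Why: The para formyl group stabilises the Meisenheimer adduct and fluoride is the best leaving group for addition–elimination (SNAr), while the two flanking methoxy groups lie in the ring plane and leave the perpendicular approach open.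

Step 12
Reactants: 27 tetramer aldehyde 4-{2-[4-(3-ethoxy-4,5-dimethoxyphenoxy)-3,5-dimethoxyphenoxy]-3,4,5-trimethoxyphenoxy}-3,5-dimethoxybenzaldehyde
Product: 29 tetramer phenol 4-{2-[4-(3-ethoxy-4,5-dimethoxyphenoxy)-3,5-dimethoxyphenoxy]-3,4,5-trimethoxyphenoxy}-3,5-dimethoxyphenol, via tetramer formate 28 (not isolated)
Conditions: mCPBA, CH2Cl2, 0 °C to rt; aqueous NaHCO3 wash; then K2CO3 (cat.), MeOH, rt, argon
Reagents that add atoms: 3-chloroperoxybenzoic acid (mCPBA), OOC(=O)c1cccc(Cl)c1
Why: A 4-aryloxy-3,5-dimethoxyphenyl group migrates like the 3,4,5-trimethoxyphenyl group of the parent aldehyde, which is known to give its phenol this way (Baeyer–Villiger oxidation, Dakin-type).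

Step 13
Reactants: 29 tetramer phenol 4-{2-[4-(3-ethoxy-4,5-dimethoxyphenoxy)-3,5-dimethoxyphenoxy]-3,4,5-trimethoxyphenoxy}-3,5-dimethoxyphenol; 22 bromo aldehyde 2-bromo-3,4,5-trimethoxybenzaldehyde
Product: 30 pentamer aldehyde (ring D oxygen carries a 6-formyl-2,3,4-trimethoxyphenyl ring C)
Conditions: CuI (10 mol %), N,N-dimethylglycine hydrochloride (30 mol %), Cs2CO3, 1,4-dioxane, 100 °C, argon
Reagents that add atoms: none
Why: The ring D hydroxyl is again flanked by two C–H positions, so the coupling repeats step 9 (Ullmann diaryl ether synthesis).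

Step 14
Reactants: 30 pentamer aldehyde
Product: 32 pentamer phenol (ring C hydroxyl in place of the formyl group), via pentamer formate 31 (not isolated)
Conditions: mCPBA, CH2Cl2, 0 °C to rt; aqueous NaHCO3 wash; then K2CO3 (cat.), MeOH, rt, argon
Reagents that add atoms: 3-chloroperoxybenzoic acid (mCPBA), OOC(=O)c1cccc(Cl)c1
Why: Ring C has the same donor pattern as ring E in step 10, so aryl migration and formate methanolysis should proceed alike (Baeyer–Villiger oxidation, Dakin-type).

Step 15
Reactants: 32 pentamer phenol; 26 fluoro aldehyde 4-fluoro-3,5-dimethoxybenzaldehyde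
Product: 33 hexamer aldehyde (ring C oxygen carries a 4-formyl-2,6-dimethoxyphenyl ring B)
Conditions: Cs2CO3, DMSO, 120 °C, argon
Reagents that add atoms: none
Why: The ring C phenoxide displaces the para-formyl-activated fluoride as in step 11 (SNAr).

Step 16
Reactants: 33 hexamer aldehyde
Product: 35 hexamer phenol (ring B hydroxyl in place of the formyl group), via hexamer formate 34 (not isolated)
Conditions: mCPBA, CH2Cl2, 0 °C to rt; aqueous NaHCO3 wash; then K2CO3 (cat.), MeOH, rt, argon
Reagents that add atoms: 3-chloroperoxybenzoic acid (mCPBA), OOC(=O)c1cccc(Cl)c1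
Why: Ring B has the same donor pattern as ring D in step 12 (Baeyer–Villiger oxidation, Dakin-type).

Step 17
Reactants: 35 hexamer phenol; 26 fluoro aldehyde 4-fluoro-3,5-dimethoxybenzaldehyde
Product: 36 heptamer aldehyde (ring B oxygen carries a 4-formyl-2,6-dimethoxyphenyl ring A)
Conditions: Cs2CO3, DMSO, 120 °C, argon
Reagents that add atoms: none
Why: The unhindered ring B phenoxide is the easiest nucleophile of the three fluoride displacements (SNAr).

Step 18
Reactants: 36 heptamer aldehyde
Product: 38 heptamer phenol (ring A hydroxyl in place of the formyl group), via heptamer formate 37 (not isolated)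
Conditions: mCPBA, CH2Cl2, 0 °C to rt; aqueous NaHCO3 wash; then K2CO3 (cat.), MeOH, rt, argon
Reagents that add atoms: 3-chloroperoxybenzoic acid (mCPBA), OOC(=O)c1cccc(Cl)c1
Why: The formyl group of ring A is exchanged for the para hydroxyl of the terminal unit in the same way as in steps 12 and 16 (Baeyer–Villiger oxidation, Dakin-type).

Step 19
Reactants: 38 heptamer phenol
Product: 39 target polyphenol (the heptamer bearing eighteen free hydroxyls)
Conditions: BBr3 (40 equiv), CH2Cl2, −78 °C to rt; then H2O, 0 °C, argon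
Reagents that add atoms: none
Why: BBr3 cleaves aryl methyl and ethyl ethers by bromide attack on the alkyl group of the boron-complexed ether and leaves diaryl ethers untouched (Lewis acid ether cleavage), so the sixteen methyl ethers and the one ethyl ether should fall in one operation; the polyphenol is isolated by reverse-phase chromatography under exclusion of air.

**Compound list**
1 | 2,6-dimethoxy-1,4-benzoquinone | COC1=CC(=O)C=C(OC)C1=O | starting material
2 | 2,6-dimethoxybenzene-1,4-diol | COc1cc(O)cc(OC)c1O | intermediate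
3 | 2,6-dimethoxy-4-(triisopropylsilyloxy)phenol | COc1cc(O[Si](C(C)C)(C(C)C)C(C)C)cc(OC)c1O | intermediate
4 | trichloroethylene | ClC=C(Cl)Cl | starting material
5 | potassium 2,6-dimethoxy-4-(triisopropylsilyloxy)phenoxide | COc1cc(O[Si](C(C)C)(C(C)C)C(C)C)cc(OC)c1[O-].[K+] | intermediate
6 | dichloroacetylene | ClC#CCl | intermediate
7 | (E)-1,2-dichlorovinyl 2,6-dimethoxy-4-(triisopropylsilyloxy)phenyl ether | Cl/C=C(/Cl)Oc1c(OC)cc(O[Si](C(C)C)(C(C)C)C(C)C)cc1OC | intermediate
8 | chloroethynyl 2,6-dimethoxy-4-(triisopropylsilyloxy)phenyl ether | ClC#COc1c(OC)cc(O[Si](C(C)C)(C(C)C)C(C)C)cc1OC | intermediate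
9 | lithium [2,6-dimethoxy-4-(triisopropylsilyloxy)phenoxy]acetylide | [Li]C#COc1c(OC)cc(O[Si](C(C)C)(C(C)C)C(C)C)cc1OC | intermediate
10 | ethynyl 2,6-dimethoxy-4-(triisopropylsilyloxy)phenyl ether (ring F ynol ether) | C#COc1c(OC)cc(O[Si](C(C)C)(C(C)C)C(C)C)cc1OC | intermediate
11 | methoxyacetyl chloride | COCC(Cl)=O | starting material
12 | ethoxyacetylene | CCOC#C | starting material
13 | methoxyketene | COC=C=O | intermediate
14 | 3-ethoxy-4-methoxycyclobut-2-en-1-one (racemic) | O=C1C=C(OCC)C1OC | intermediate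
15 | (Z)-3-ethoxy-4-methoxybuta-1,3-dien-1-one | O=C=C/C(OCC)=C/OC | intermediate
16 | 3-[2,6-dimethoxy-4-(triisopropylsilyloxy)phenoxy]-4-[(Z)-1-ethoxy-2-methoxyethenyl]cyclobut-2-en-1-one (racemic) | O=C1C=C(Oc2c(OC)cc(O[Si](C(C)C)(C(C)C)C(C)C)cc2OC)C1/C(OCC)=C/OC | intermediate
17 | (3E,5Z)-3-[2,6-dimethoxy-4-(triisopropylsilyloxy)phenoxy]-5-ethoxy-6-methoxyhexa-1,3,5-trien-1-one | O=C=C/C(Oc1c(OC)cc(O[Si](C(C)C)(C(C)C)C(C)C)cc1OC)=C\C(OCC)=C\OC | intermediate
18 | 3-[2,6-dimethoxy-4-(triisopropylsilyloxy)phenoxy]-5-ethoxy-6-methoxycyclohexa-2,4-dien-1-one (racemic) | O=C1C=C(Oc2c(OC)cc(O[Si](C(C)C)(C(C)C)C(C)C)cc2OC)C=C(OCC)C1OC | intermediate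
19 | 5-[2,6-dimethoxy-4-(triisopropylsilyloxy)phenoxy]-3-ethoxy-2-methoxyphenol | Oc1cc(Oc2c(OC)cc(O[Si](C(C)C)(C(C)C)C(C)C)cc2OC)cc(OCC)c1OC | intermediate
20 | [4-(3-ethoxy-4,5-dimethoxyphenoxy)-3,5-dimethoxyphenoxy]triisopropylsilane | CCOc1cc(Oc2c(OC)cc(O[Si](C(C)C)(C(C)C)C(C)C)cc2OC)cc(OC)c1OC | intermediate
21 | 4-(3-ethoxy-4,5-dimethoxyphenoxy)-3,5-dimethoxyphenol | CCOc1cc(Oc2c(OC)cc(O)cc2OC)cc(OC)c1OC | intermediate
22 | 2-bromo-3,4,5-trimethoxybenzaldehyde | COc1cc(C=O)c(Br)c(OC)c1OC | starting material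
23 | trimer aldehyde, 2-[4-(3-ethoxy-4,5-dimethoxyphenoxy)-3,5-dimethoxyphenoxy]-3,4,5-trimethoxybenzaldehyde | CCOc1cc(Oc2c(OC)cc(Oc3c(C=O)cc(OC)c(OC)c3OC)cc2OC)cc(OC)c1OC | intermediate
24 | trimer formate, 2-[4-(3-ethoxy-4,5-dimethoxyphenoxy)-3,5-dimethoxyphenoxy]-3,4,5-trimethoxyphenyl formate | CCOc1cc(Oc2c(OC)cc(Oc3c(OC=O)cc(OC)c(OC)c3OC)cc2OC)cc(OC)c1OC | intermediate
25 | trimer phenol, 2-[4-(3-ethoxy-4,5-dimethoxyphenoxy)-3,5-dimethoxyphenoxy]-3,4,5-trimethoxyphenol | CCOc1cc(Oc2c(OC)cc(Oc3c(O)cc(OC)c(OC)c3OC)cc2OC)cc(OC)c1OC | intermediate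
26 | 4-fluoro-3,5-dimethoxybenzaldehyde | COc1cc(C=O)cc(OC)c1F | starting material
27 | tetramer aldehyde, 4-{2-[4-(3-ethoxy-4,5-dimethoxyphenoxy)-3,5-dimethoxyphenoxy]-3,4,5-trimethoxyphenoxy}-3,5-dimethoxybenzaldehyde | CCOc1cc(Oc2c(OC)cc(Oc3c(Oc4c(OC)cc(C=O)cc4OC)cc(OC)c(OC)c3OC)cc2OC)cc(OC)c1OC | intermediate
28 | tetramer formate, 4-{2-[4-(3-ethoxy-4,5-dimethoxyphenoxy)-3,5-dimethoxyphenoxy]-3,4,5-trimethoxyphenoxy}-3,5-dimethoxyphenyl formate | CCOc1cc(Oc2c(OC)cc(Oc3c(Oc4c(OC)cc(OC=O)cc4OC)cc(OC)c(OC)c3OC)cc2OC)cc(OC)c1OC | intermediate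
29 | tetramer phenol, 4-{2-[4-(3-ethoxy-4,5-dimethoxyphenoxy)-3,5-dimethoxyphenoxy]-3,4,5-trimethoxyphenoxy}-3,5-dimethoxyphenol | CCOc1cc(Oc2c(OC)cc(Oc3c(Oc4c(OC)cc(O)cc4OC)cc(OC)c(OC)c3OC)cc2OC)cc(OC)c1OC | intermediate
30 | pentamer aldehyde, the tetramer phenol O-arylated on ring D by a 6-formyl-2,3,4-trimethoxyphenyl group (ring C) | CCOc1cc(Oc2c(OC)cc(Oc3c(Oc4c(OC)cc(Oc5c(C=O)cc(OC)c(OC)c5OC)cc4OC)cc(OC)c(OC)c3OC)cc2OC)cc(OC)c1OC | intermediate
31 | pentamer formate, formyloxy in place of the formyl group on ring C | CCOc1cc(Oc2c(OC)cc(Oc3c(Oc4c(OC)cc(Oc5c(OC=O)cc(OC)c(OC)c5OC)cc4OC)cc(OC)c(OC)c3OC)cc2OC)cc(OC)c1OC | intermediate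
32 | pentamer phenol, hydroxyl in place of the formyl group on ring C | CCOc1cc(Oc2c(OC)cc(Oc3c(Oc4c(OC)cc(Oc5c(O)cc(OC)c(OC)c5OC)cc4OC)cc(OC)c(OC)c3OC)cc2OC)cc(OC)c1OC | intermediate
33 | hexamer aldehyde, the pentamer phenol O-arylated on ring C by a 4-formyl-2,6-dimethoxyphenyl group (ring B) | CCOc1cc(Oc2c(OC)cc(Oc3c(Oc4c(OC)cc(Oc5c(Oc6c(OC)cc(C=O)cc6OC)cc(OC)c(OC)c5OC)cc4OC)cc(OC)c(OC)c3OC)cc2OC)cc(OC)c1OC | intermediate
34 | hexamer formate, formyloxy in place of the formyl group on ring B | CCOc1cc(Oc2c(OC)cc(Oc3c(Oc4c(OC)cc(Oc5c(Oc6c(OC)cc(OC=O)cc6OC)cc(OC)c(OC)c5OC)cc4OC)cc(OC)c(OC)c3OC)cc2OC)cc(OC)c1OC | intermediate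
35 | hexamer phenol, hydroxyl in place of the formyl group on ring B | CCOc1cc(Oc2c(OC)cc(Oc3c(Oc4c(OC)cc(Oc5c(Oc6c(OC)cc(O)cc6OC)cc(OC)c(OC)c5OC)cc4OC)cc(OC)c(OC)c3OC)cc2OC)cc(OC)c1OC | intermediate
36 | heptamer aldehyde, the hexamer phenol O-arylated on ring B by a 4-formyl-2,6-dimethoxyphenyl group (ring A) | CCOc1cc(Oc2c(OC)cc(Oc3c(Oc4c(OC)cc(Oc5c(Oc6c(OC)cc(Oc7c(OC)cc(C=O)cc7OC)cc6OC)cc(OC)c(OC)c5OC)cc4OC)cc(OC)c(OC)c3OC)cc2OC)cc(OC)c1OC | intermediate
37 | heptamer formate, formyloxy in place of the formyl group on ring A | CCOc1cc(Oc2c(OC)cc(Oc3c(Oc4c(OC)cc(Oc5c(Oc6c(OC)cc(Oc7c(OC)cc(OC=O)cc7OC)cc6OC)cc(OC)c(OC)c5OC)cc4OC)cc(OC)c(OC)c3OC)cc2OC)cc(OC)c1OC | intermediate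
38 | heptamer phenol, ring A hydroxyl free, sixteen methyl ethers and one ethyl ether | CCOc1cc(Oc2c(OC)cc(Oc3c(Oc4c(OC)cc(Oc5c(Oc6c(OC)cc(Oc7c(OC)cc(O)cc7OC)cc6OC)cc(OC)c(OC)c5OC)cc4OC)cc(OC)c(OC)c3OC)cc2OC)cc(OC)c1OC | intermediate
39 | CNP0292517.0, heptameric phloroglucinol ether bearing eighteen free hydroxyls | Oc1cc(O)c(Oc2cc(O)c(Oc3cc(O)c(O)c(O)c3Oc3cc(O)c(Oc4cc(O)c(O)c(O)c4Oc4cc(O)c(Oc5cc(O)c(O)c(O)c5)c(O)c4)c(O)c3)c(O)c2)c(O)c1 | target

**Step count**
Total: 19 steps. Longest linear sequence: 18 steps (steps 1 to 4 and 6 to 19); step 5 is a one-step side branch.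

**Steps most likely to fail**

1. Step 6 (proposed new method). The terminal aryl ynol ether may oligomerise before it meets the ketene, the donor-substituted vinylketene may dimerise or react sluggishly in the (2+2) step, and free vinylketene may acylate the product phenol. The fallback uses known chemistry and buys ring G instead of building it, so that steps 3 to 7 are no longer needed; it sets out from 3 and comes back to the route at 20. Commercial 5-bromo-2,3-dimethoxybenzaldehyde would be oxidised by mCPBA to 5-bromo-2,3-dimethoxyphenyl formate F1, which K2CO3 in MeOH cleaves to 5-bromo-2,3-dimethoxyphenol F2. Ethylation (EtI, K2CO3, acetone) gives 5-bromo-1-ethoxy-2,3-dimethoxybenzene F3. Bromine–lithium exchange (n-BuLi, THF, −78 °C) gives (3-ethoxy-4,5-dimethoxyphenyl)lithium F4, which is trapped by B(OiPr)3 and hydrolysed by aqueous HCl to (3-ethoxy-4,5-dimethoxyphenyl)boronic acid F5. Chan–Lam–Evans coupling of F5 to the hindered phenol 3 (Cu(OAc)2, pyridine, 4 Å molecular sieves, CH2Cl2, air, rt), a coupling that tolerates two ortho substituents on the phenol as well as a silyl ether, should give 20 directly.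

2. Step 11 (the same operation recurs in steps 15 and 17). Attack at the fluoride carbon flanked by two methoxy groups may be slow, which would force temperatures at which the electron-rich phenoxide is oxidised or the aldehyde degrades. The fallback sets out from 25 and comes back at 27. The bond is made by CuI catalysis instead of addition–elimination: 25 and commercial 4-bromo-3,5-dimethoxybenzaldehyde are coupled by CuI, picolinic acid and K3PO4 in DMSO at 90 °C (Ullmann diaryl ether synthesis under conditions developed for hindered partners). This gives 27 itself, so no compound outside the list arises (F0).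

3. Step 19. Cleavage of seventeen ethers may stop short and leave inseparable partly alkylated material, and the free polyphenol may be oxidised by air during isolation. The fallback sets out from 38 and comes back at 39. The ethers are cleaved by the hard acid–soft nucleophile pair AlCl3/EtSH in CH2Cl2, the mixture is quenched by dilute aqueous HCl, and the crude polyphenol is acetylated at once (Ac2O, pyridine) to the target octadecaacetate F6. This ester is stable to air, can be purified on silica and, if alkyl groups remain, resubmitted. Transesterification by catalytic NaOMe in MeOH under argon, followed by neutralisation over an acidic ion-exchange resin, releases 39.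

**Further compounds**
F1 | step 6 | 5-bromo-2,3-dimethoxyphenyl formate | O=COc1cc(Br)cc(OC)c1OC
F2 | step 6 | 5-bromo-2,3-dimethoxyphenol | Oc1cc(Br)cc(OC)c1OC
F3 | step 6 | 5-bromo-1-ethoxy-2,3-dimethoxybenzene | CCOc1cc(Br)cc(OC)c1OC
F4 | step 6 | (3-ethoxy-4,5-dimethoxyphenyl)lithium | [Li]c1cc(OCC)c(OC)c(OC)c1
F5 | step 6 | (3-ethoxy-4,5-dimethoxyphenyl)boronic acid | CCOc1cc(B(O)O)cc(OC)c1OC
F0 | step 11 | none | none
F6 | step 19 | octadecaacetate of the target | CC(=O)Oc1cc(OC(C)=O)c(Oc2cc(OC(C)=O)c(Oc3cc(OC(C)=O)c(OC(C)=O)c(OC(C)=O)c3Oc3cc(OC(C)=O)c(Oc4cc(OC(C)=O)c(OC(C)=O)c(OC(C)=O)c4Oc4cc(OC(C)=O)c(Oc5cc(OC(C)=O)c(OC(C)=O)c(OC(C)=O)c5)c(OC(C)=O)c4)c(OC(C)=O)c3)c(OC(C)=O)c2)c(OC(C)=O)c1
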